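| setting | winter | spring | Monday's | Tuesday's |
|---|---|---|---|---|
| electrophile | 0.50 M | 0.50 M | 0.50 M | 0.50 M |
| nucleophile | 0.45 M | 0.45 M | 0.450 M | 0.450 M |
| free base | 0.56 M | 0.60 M | 0.550 M | 0.720 M |
| remark | run made earlier | run made earlier |  |  |
| time |  |  | 15 min | 15 min |

| run | time / min | electrophile / % | target / % |
|---|---|---|---|
| winter | 1.33 | 84.8 | 2.9 |
| winter | 3.00 | 71.6 | 7.2 |
| winter | 6.00 | 54.4 | 11.4 |
| winter | 15.0 | 31.5 | 18.9 |
| spring | 4.00 | 64.1 | 9.2 |
| spring | 8.00 | 47.1 | 14.4 |
| spring | 12.0 | 36.2 | 16.7 |
| spring | 15.0 | 30.2 | 19.7 |

(standard deviation of a reading: 0.5 percentage points)

* part of the electrophile that has reacted at the end, Monday's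
* part of the electrophile that has reacted at the end, Tuesday's
* what raising the concentration of free base from its lowest to its highest value here does to the part of the electrophile that has reacted (changes below 5 percentage points count as none) (it rises / no change / it falls)

- percentages count the electrophile that a species holds: one self-condensation product counts as two
- target is meant together with its crystals
- solid, in amounts per volume of the solution: crystals
- what may be going on: electrophile + nucleophile -> acid set free + target; nucleophile + acid set free <-> protonated nucleophile; acid set free + free base <-> salt of the base; crystals <-> target; 2 electrophile -> self-condensation product

**Acid load.** The ratio I reckon with is acid set free per nucleophile charged. Each target brings one acid, and Monday's and Tuesday's charge the same electrophile and nucleophile as the winter run. So the winter reading of 18.9% target at 15.0 min gives 21.0% of the nucleophile charge. I call this the acid load.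

**Both ends.** Each target also uses one nucleophile. If the nucleophile binds the acid, its free fraction ends at 58.0%. If the free base, the acid scavenger, binds the acid instead, that fraction ends at 79.0%. Taking the mean free nucleophile as midway between start and end, the target route differs between these ends by a factor of 1.13. So I reckon a shift of about 2.5 percentage points in the winter target between these ends, and I call this the swing.

**Turned round.** In the proposed scheme self-condensation takes no base, so the free base reaches the electrophile through the nucleophile. The opposite outcome needs 5 points in the reacted electrophile; I count the whole swing as reacted electrophile, and it is half of that. Because it stays below the margin, I expect no change, with both flasks near winter's 68.5% reacted. A run could overturn this by showing a step from free base to electrophile outside the scheme, or a target reading that lifts the swing to the margin.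

**The forecast.** It gives 68.5% for Monday's and 70.5% for Tuesday's, so no change, holding that “More base should therefore barely change free nucleophile”.

**The flask.** Monday's gives 69.1% and Tuesday's 69.2%, so no change: the change is 0.027 points, less than the swing. Monday's keeps 61.2% of its nucleophile free at the end, closer to the lower end of 58.0% than to the upper.

    electrophile + nucleophile → acid set free + target (k = 0.00111 /M/s)
    nucleophile + acid set free ⇌ protonated nucleophile, settled at all times (K = 48.8 /M)
    acid set free + free base ⇌ salt of the base, settled at all times (K = 2.70 /M)
    crystals ⇌ target, rate k4*(cs4 - [target]) while solid is left; crystals form when [target] > cs4 (solubility = 0.0880 M, k = 0.0436 /s)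
    2 electrophile → self-condensation product (k = 0.00174 /M/s)

**Second flask.** The neighbour with 1.1 M of nucleophile holds 40.2% target at the end, so its acid load is 18.3% and its lower end is 63.4%. The computed flask keeps 64.7% of that nucleophile free.

The data stem from a simulated flask from invented constants; the scatter is artificial.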